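## Retrosynthetic overview

- Target 20 comes from its tris-silyl ether 19. Ring C (the 4-hydroxy-2-pyranone on C3) is built last from the C3 vinyl group of 14, through methyl ketone 15, enol silane 16 and malonyl dichloride 17.
- The strategy rests on ring A (O1, C2, C3, C3a, C7a): O1–C2–C3 joins a nucleophilic oxygen to an electrophilic allylic carbon, while C7a and C3a of ring B are the alkoxy-bearing acceptor carbon and the enolate carbon of a 4-methoxy-2-pyranone.
- Ring A is therefore cut at O1–C7a and C3–C3a: a (3+2) annulation of the trans aryl vinyl epoxide 5 with styrylpyranone 11 under zerovalent palladium.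
- Epoxide 5 comes from diene 4 by Shi epoxidation (4 from aldehyde 2, from 1). Pyranone 11 comes from 8 and aldehyde 7 (from 6) by vinylogous aldol addition and dehydration.
- Ring order: ring B is bought with 8, ring A closes in step 7, ring C closes in step 10.

Key step: step 7

Remark 1: the target SMILES is read as the trans (2S,3S) isomer (catechol on C2, ring C on C3, on opposite faces of ring A).
Remark 2: triisopropylsilyl replaces tert-butyldimethylsilyl on all three phenols. Aryl TIPS ethers should better tolerate the aqueous carbonate of step 3 and the transient methoxide of step 7, and are still cleaved by fluoride.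

## Route

Step 1
Reactants: 1 3,4-dihydroxybenzaldehyde
Product: 2 3,4-bis(triisopropylsilyloxy)benzaldehyde
Conditions: i-Pr3SiCl, imidazole, DMAP (cat.), DMF, 40 °C
Reagents that add atoms: chlorotriisopropylsilane, CC(C)[Si](Cl)(C(C)C)C(C)C
Why: Imidazole-promoted silylation of both phenols (Corey silylation) leaves the aldehyde untouched and involves no stereocentre.

Step 2
Reactants: 2 3,4-bis(triisopropylsilyloxy)benzaldehyde; 3 diethyl allylphosphonate
Product: 4 (E)-1-[3,4-bis(triisopropylsilyloxy)phenyl]buta-1,3-diene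
Conditions: 3, n-BuLi, THF, −78 °C; then 2, DMPU, −78 °C to rt
Reagents that add atoms: none
Why: Horner–Wadsworth–Emmons olefination, in which the lithiated allylphosphonate adds through its α-carbon and loses diethyl phosphate, should give the terminal diene with the thermodynamically preferred (E) geometry.

Step 3
Reactants: 4 (E)-1-[3,4-bis(triisopropylsilyloxy)phenyl]buta-1,3-diene
Product: 5 (2R,3R)-2-[3,4-bis(triisopropylsilyloxy)phenyl]-3-vinyloxirane
Conditions: Shi ketone from D-fructose (30 mol%), Oxone (2KHSO5·KHSO4·K2SO4), K2CO3, Bu4NHSO4, Na2B4O7/Na2EDTA buffer, MeCN–CH2(OMe)2, 0 °C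
Reagents that add atoms: potassium peroxymonosulfate (KHSO5 of Oxone), [K+].[O-]S(=O)(=O)OO
Why: Shi asymmetric epoxidation, in which the chiral dioxirane transfers oxygen through a spiro transition state to the trans-disubstituted styrenyl bond (more electron-rich than the terminal vinyl), should set both centres as (2R,3R) by catalyst control as with trans-β-methylstyrene, while the basic buffer protects the acid-labile aryl epoxide.

Step 4
Reactants: 6 4-hydroxybenzaldehyde
Product: 7 4-(triisopropylsilyloxy)benzaldehyde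
Conditions: i-Pr3SiCl, imidazole, DMF, rt
Reagents that add atoms: chlorotriisopropylsilane, CC(C)[Si](Cl)(C(C)C)C(C)C
Why: Imidazole-promoted phenol silylation (Corey silylation) gives an aldehyde that tolerates the strong base of the next step.

Step 5
Reactants: 8 4-methoxy-6-methyl-2H-pyran-2-one; 7 4-(triisopropylsilyloxy)benzaldehyde
Product: 9 racemic 6-{2-hydroxy-2-[4-(triisopropylsilyloxy)phenyl]ethyl}-4-methoxy-2H-pyran-2-one
Conditions: LiN(i-Pr)2, THF, −78 °C; then 7; AcOH quench
Reagents that add atoms: none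
Why: Vinylogous aldol addition, in which the amide base removes a proton from the 6-methyl group and the extended dienolate adds to the aldehyde; the carbinol centre is racemic and is destroyed in step 6.

Step 6
Reactants: 9 racemic 6-{2-hydroxy-2-[4-(triisopropylsilyloxy)phenyl]ethyl}-4-methoxy-2H-pyran-2-one
Product: 11 4-methoxy-6-[(E)-4-(triisopropylsilyloxy)styryl]-2H-pyran-2-one, via mesylate 10 (not isolated)
Conditions: MsCl, Et3N, CH2Cl2, 0 °C; then DBU, rt
Reagents that add atoms: none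
Why: Mesylation followed by E1cB elimination through the vinylogous enolate should give the fully conjugated (E)-styryl alkene as the favoured geometry.

Step 7
Reactants: 5 (2R,3R)-2-[3,4-bis(triisopropylsilyloxy)phenyl]-3-vinyloxirane; 11 4-methoxy-6-[(E)-4-(triisopropylsilyloxy)styryl]-2H-pyran-2-one
Product: 14 (2S,3S)-2-[3,4-bis(triisopropylsilyloxy)phenyl]-6-[(E)-4-(triisopropylsilyloxy)styryl]-3-vinyl-2,3-dihydro-4H-furo[3,2-c]pyran-4-one, via palladium allyl alkoxide 12 (not isolated), via methoxy ketal 13 (not isolated)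
Conditions: Pd2(dba)3·CHCl3 (2.5 mol%), PPh3 (10 mol%), THF, 25–40 °C, slow addition of 5 (1.3 equiv)
Reagents that add atoms: none
Why: Proposed new method: zerovalent palladium ionises the allylic C–O bond of 5 with inversion to the zwitterion 12, whose benzylic alkoxide adds to C4 of pyranone 11 (the later C7a); the lactone enolate so formed (the later C3a) alkylates the proximal allyl terminus anti to palladium to give ketal 13, and loss of methanol restores the pyranone. The closest known reaction type is the palladium-catalysed (3+2) cycloaddition of vinyl epoxides with doubly activated Michael acceptors to tetrahydrofurans; untested here are the weaker 4-alkoxypyranone acceptor and the terminating elimination. Ring A closes in a 5-exo mode by C3–C3a bond formation, the distal terminus being out of reach without a seven-membered ring. C2 comes unchanged from the epoxide and C3 is formed with net retention through two inversions, so the trans (2R,3R) epoxide maps onto the trans (2S,3S) product; if the allyl complex equilibrates by π–σ–π isomerisation, the closure that keeps vinyl and aryl trans is still the less strained one. The step needs attack of the alkoxide at C4 in preference to the lactone carbonyl and C6, and capture of 12 faster than its hydride shift to an aryl ketone: only the C4 adduct places an enolate within reach of the allyl cation, so reversible misadditions can return, and slow addition of 5 keeps the concentration of 12 low.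

Step 8
Reactants: 14 (2S,3S)-2-[3,4-bis(triisopropylsilyloxy)phenyl]-6-[(E)-4-(triisopropylsilyloxy)styryl]-3-vinyl-2,3-dihydro-4H-furo[3,2-c]pyran-4-one
Product: 15 (2S,3S)-3-acetyl-2-[3,4-bis(triisopropylsilyloxy)phenyl]-6-[(E)-4-(triisopropylsilyloxy)styryl]-2,3-dihydro-4H-furo[3,2-c]pyran-4-one
Conditions: PdCl2 (10 mol%), CuCl (co-catalyst), O2 (1 atm), DMF–H2O (7:1), rt
Reagents that add atoms: water, O
Why: Tsuji–Wacker oxidation, by Markovnikov hydroxypalladation of the monosubstituted alkene and β-hydride elimination, should give the methyl ketone while the 1,2-disubstituted styryl bond and the ring alkenes react much more slowly and C3 is not touched.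

Step 9
Reactants: 15 (2S,3S)-3-acetyl-2-[3,4-bis(triisopropylsilyloxy)phenyl]-6-[(E)-4-(triisopropylsilyloxy)styryl]-2,3-dihydro-4H-furo[3,2-c]pyran-4-one
Product: 16 (2S,3S)-2-[3,4-bis(triisopropylsilyloxy)phenyl]-6-[(E)-4-(triisopropylsilyloxy)styryl]-3-[1-(trimethylsilyloxy)vinyl]-2,3-dihydro-4H-furo[3,2-c]pyran-4-one
Conditions: LiN(SiMe3)2, Me3SiCl, Et3N, THF, −78 °C (internal quench); pentane filtration, used crude
Reagents that add atoms: chlorotrimethylsilane, C[Si](C)(C)Cl
Why: Kinetic enolisation with in situ silylation should take the unhindered methyl protons, because the tertiary C3–H is screened by the cis aryl group on C2 and by the C4 carbonyl, so the less substituted enol silane forms and C3 keeps its configuration.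

Step 10
Reactants: 16 (2S,3S)-2-[3,4-bis(triisopropylsilyloxy)phenyl]-6-[(E)-4-(triisopropylsilyloxy)styryl]-3-[1-(trimethylsilyloxy)vinyl]-2,3-dihydro-4H-furo[3,2-c]pyran-4-one; 17 malonyl dichloride
Product: 19 (2S,3S)-2-[3,4-bis(triisopropylsilyloxy)phenyl]-3-(4-hydroxy-2-oxo-2H-pyran-6-yl)-6-[(E)-4-(triisopropylsilyloxy)styryl]-2,3-dihydro-4H-furo[3,2-c]pyran-4-one, via keto acid chloride 18 (not isolated)
Conditions: 17 (1.1 equiv), Et2O, −78 to 0 °C
Reagents that add atoms: none
Why: Effenberger pyranone synthesis, in which the enol silane is C-acylated by malonyl dichloride to 18 and the enol oxygen of the new 1,3-diketone closes onto the acid chloride (6-exo-trig lactonisation) before tautomerising to the 4-hydroxy-2-pyranone; C3 is not involved.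

Step 11
Reactants: 19 (2S,3S)-2-[3,4-bis(triisopropylsilyloxy)phenyl]-3-(4-hydroxy-2-oxo-2H-pyran-6-yl)-6-[(E)-4-(triisopropylsilyloxy)styryl]-2,3-dihydro-4H-furo[3,2-c]pyran-4-one
Product: 20 (2S,3S)-2-(3,4-dihydroxyphenyl)-3-(4-hydroxy-2-oxo-2H-pyran-6-yl)-6-[(E)-4-hydroxystyryl]-2,3-dihydro-4H-furo[3,2-c]pyran-4-one
Conditions: Bu4NF, AcOH (1:1), THF, 0 °C
Reagents that add atoms: none
Why: Fluoride-mediated desilylation of the three aryl silyl ethers, buffered with acetic acid so that the phenoxides are protonated at once, which should prevent epimerisation at C3 and expulsion of O1 from C2 through a quinone methide.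

## Compound list

1 | 3,4-dihydroxybenzaldehyde | O=Cc1ccc(O)c(O)c1 | starting material
2 | 3,4-bis(triisopropylsilyloxy)benzaldehyde | O=Cc1ccc(O[Si](C(C)C)(C(C)C)C(C)C)c(O[Si](C(C)C)(C(C)C)C(C)C)c1 | intermediate
3 | diethyl allylphosphonate | C=CCP(=O)(OCC)OCC | starting material
4 | (E)-1-[3,4-bis(triisopropylsilyloxy)phenyl]buta-1,3-diene | C=C/C=C/c1ccc(O[Si](C(C)C)(C(C)C)C(C)C)c(O[Si](C(C)C)(C(C)C)C(C)C)c1 | intermediate
5 | (2R,3R)-2-[3,4-bis(triisopropylsilyloxy)phenyl]-3-vinyloxirane (trans) | C=C[C@H]1O[C@@H]1c1ccc(O[Si](C(C)C)(C(C)C)C(C)C)c(O[Si](C(C)C)(C(C)C)C(C)C)c1 | intermediate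
6 | 4-hydroxybenzaldehyde | O=Cc1ccc(O)cc1 | starting material
7 | 4-(triisopropylsilyloxy)benzaldehyde | O=Cc1ccc(O[Si](C(C)C)(C(C)C)C(C)C)cc1 | intermediate
8 | 4-methoxy-6-methyl-2H-pyran-2-one | COc1cc(C)oc(=O)c1 | starting material
9 | racemic 6-{2-hydroxy-2-[4-(triisopropylsilyloxy)phenyl]ethyl}-4-methoxy-2H-pyran-2-one | COc1cc(CC(O)c2ccc(O[Si](C(C)C)(C(C)C)C(C)C)cc2)oc(=O)c1 | intermediate
10 | methanesulfonate of 9 (not isolated) | COc1cc(CC(OS(C)(=O)=O)c2ccc(O[Si](C(C)C)(C(C)C)C(C)C)cc2)oc(=O)c1 | intermediate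
11 | 4-methoxy-6-[(E)-4-(triisopropylsilyloxy)styryl]-2H-pyran-2-one | COc1cc(/C=C/c2ccc(O[Si](C(C)C)(C(C)C)C(C)C)cc2)oc(=O)c1 | intermediate
12 | zwitterionic allylpalladium alkoxide from 5 (not isolated; drawn as the σ-allyl form, phosphines omitted) | [O-][C@H](c1ccc(O[Si](C(C)C)(C(C)C)C(C)C)c(O[Si](C(C)C)(C(C)C)C(C)C)c1)/C=C/C[Pd+] | intermediate
13 | (2S,3S)-2-[3,4-bis(triisopropylsilyloxy)phenyl]-7a-methoxy-6-[(E)-4-(triisopropylsilyloxy)styryl]-3-vinyl-2,3,3a,7a-tetrahydro-4H-furo[3,2-c]pyran-4-one (not isolated; C3a and C7a not assigned) | C=C[C@H]1C2C(=O)OC(/C=C/c3ccc(O[Si](C(C)C)(C(C)C)C(C)C)cc3)=CC2(OC)O[C@@H]1c1ccc(O[Si](C(C)C)(C(C)C)C(C)C)c(O[Si](C(C)C)(C(C)C)C(C)C)c1 | intermediate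
14 | (2S,3S)-2-[3,4-bis(triisopropylsilyloxy)phenyl]-6-[(E)-4-(triisopropylsilyloxy)styryl]-3-vinyl-2,3-dihydro-4H-furo[3,2-c]pyran-4-one | C=C[C@H]1c2c(cc(/C=C/c3ccc(O[Si](C(C)C)(C(C)C)C(C)C)cc3)oc2=O)O[C@@H]1c1ccc(O[Si](C(C)C)(C(C)C)C(C)C)c(O[Si](C(C)C)(C(C)C)C(C)C)c1 | intermediate
15 | (2S,3S)-3-acetyl-2-[3,4-bis(triisopropylsilyloxy)phenyl]-6-[(E)-4-(triisopropylsilyloxy)styryl]-2,3-dihydro-4H-furo[3,2-c]pyran-4-one | CC(=O)[C@H]1c2c(cc(/C=C/c3ccc(O[Si](C(C)C)(C(C)C)C(C)C)cc3)oc2=O)O[C@@H]1c1ccc(O[Si](C(C)C)(C(C)C)C(C)C)c(O[Si](C(C)C)(C(C)C)C(C)C)c1 | intermediate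
16 | (2S,3S)-2-[3,4-bis(triisopropylsilyloxy)phenyl]-6-[(E)-4-(triisopropylsilyloxy)styryl]-3-[1-(trimethylsilyloxy)vinyl]-2,3-dihydro-4H-furo[3,2-c]pyran-4-one | C=C(O[Si](C)(C)C)[C@H]1c2c(cc(/C=C/c3ccc(O[Si](C(C)C)(C(C)C)C(C)C)cc3)oc2=O)O[C@@H]1c1ccc(O[Si](C(C)C)(C(C)C)C(C)C)c(O[Si](C(C)C)(C(C)C)C(C)C)c1 | intermediate
17 | malonyl dichloride | O=C(Cl)CC(=O)Cl | starting material
18 | 5-{(2S,3S)-2-[3,4-bis(triisopropylsilyloxy)phenyl]-4-oxo-6-[(E)-4-(triisopropylsilyloxy)styryl]-2,3-dihydro-4H-furo[3,2-c]pyran-3-yl}-3,5-dioxopentanoyl chloride (not isolated) | O=C(Cl)CC(=O)CC(=O)[C@H]1c2c(cc(/C=C/c3ccc(O[Si](C(C)C)(C(C)C)C(C)C)cc3)oc2=O)O[C@@H]1c1ccc(O[Si](C(C)C)(C(C)C)C(C)C)c(O[Si](C(C)C)(C(C)C)C(C)C)c1 | intermediate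
19 | (2S,3S)-2-[3,4-bis(triisopropylsilyloxy)phenyl]-3-(4-hydroxy-2-oxo-2H-pyran-6-yl)-6-[(E)-4-(triisopropylsilyloxy)styryl]-2,3-dihydro-4H-furo[3,2-c]pyran-4-one | O=c1cc(O)cc([C@H]2c3c(cc(/C=C/c4ccc(O[Si](C(C)C)(C(C)C)C(C)C)cc4)oc3=O)O[C@@H]2c2ccc(O[Si](C(C)C)(C(C)C)C(C)C)c(O[Si](C(C)C)(C(C)C)C(C)C)c2)o1 | intermediate
20 | (2S,3S)-2-(3,4-dihydroxyphenyl)-3-(4-hydroxy-2-oxo-2H-pyran-6-yl)-6-[(E)-4-hydroxystyryl]-2,3-dihydro-4H-furo[3,2-c]pyran-4-one (CNP0330607.1) | O=c1cc(O)cc([C@H]2c3c(cc(/C=C/c4ccc(O)cc4)oc3=O)O[C@@H]2c2ccc(O)c(O)c2)o1 | target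

## Step count and risks

Total step count: 11. Longest linear sequence: 8 steps (steps 1–3 and 7–11; the arm through steps 4–6 and 7–11 is equally long).

Steps most likely to fail:

Step 7 (proposed new method). The alkoxide of 12 may add too slowly to the donor-substituted C4 of 11, so that 12 is consumed by hydride shift to an aryl ketone or by opening of the lactone. The fallback makes the same two bonds in the opposite order by known reactions; it sets out from 7 and 5 and returns at 14. The dianion of commercial 4-hydroxy-6-methyl-2H-pyran-2-one (LiN(i-Pr)2, 2.2 equiv) is added to 7 to give racemic 4-hydroxy-6-{2-hydroxy-2-[4-(triisopropylsilyloxy)phenyl]ethyl}-2H-pyran-2-one F1, which is dehydrated (TsOH, toluene) to 4-hydroxy-6-[(E)-4-(triisopropylsilyloxy)styryl]-2H-pyran-2-one F2. Palladium-catalysed allylic alkylation of this acidic 1,3-dicarbonyl pronucleophile with 5 (Pd2(dba)3·CHCl3 and a Trost diamide bisphosphine ligand, the enantiomer matched to 3S being chosen by trial) is a known way to steer such pronucleophiles to the allyl terminus next to the hydroxyl group. It should give 3-{(1S,2S)-1-[3,4-bis(triisopropylsilyloxy)phenyl]-1-hydroxybut-3-en-2-yl}-4-hydroxy-6-[(E)-4-(triisopropylsilyloxy)styryl]-2H-pyran-2-one F3. Acid-catalysed cyclodehydration (pyridinium p-toluenesulfonate, 4 Å sieves, toluene) then closes ring A to the trans compound 14.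

Step 10. Hydrogen chloride released in the ring closure may ionise the electron-rich benzylic C2–O1 bond, and the doubly electrophilic acid chloride may acylate twice. The fallback separates acylation from lactonisation; it sets out from 16 and returns at 19. C-acylation of 16 with ethyl malonyl chloride (ZnCl2 cat., CH2Cl2, −78 °C) releases only chlorotrimethylsilane and gives ethyl 5-{(2S,3S)-2-[3,4-bis(triisopropylsilyloxy)phenyl]-4-oxo-6-[(E)-4-(triisopropylsilyloxy)styryl]-2,3-dihydro-4H-furo[3,2-c]pyran-3-yl}-3,5-dioxopentanoate F6. Lactonisation with catalytic DBU in toluene, where the doubly activated methylene groups take up the base before C3–H can, expels ethanol and gives 19.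

Step 8. Palladium hydride formed in the Wacker cycle may move the terminal double bond into conjugation with ring B and on to the aromatic furan, erasing C2 and C3, or the oxidation may turn toward the aldehyde. The fallback is a hydration without a hydride pathway; it sets out from 14 and returns at 15. Oxymercuration (Hg(OAc)2, THF–H2O) of the terminal alkene gives (2S,3R)-3-[2-(acetoxymercurio)-1-hydroxyethyl]-2-[3,4-bis(triisopropylsilyloxy)phenyl]-6-[(E)-4-(triisopropylsilyloxy)styryl]-2,3-dihydro-4H-furo[3,2-c]pyran-4-one F4. This is reduced in the same flask with NaBH4 to (2S,3R)-2-[3,4-bis(triisopropylsilyloxy)phenyl]-3-(1-hydroxyethyl)-6-[(E)-4-(triisopropylsilyloxy)styryl]-2,3-dihydro-4H-furo[3,2-c]pyran-4-one F5 (both carbinol epimers), and oxidation with Dess–Martin periodinane gives 15.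

Further compounds

F1 | step 7 | racemic 4-hydroxy-6-{2-hydroxy-2-[4-(triisopropylsilyloxy)phenyl]ethyl}-2H-pyran-2-one | O=c1cc(O)cc(CC(O)c2ccc(O[Si](C(C)C)(C(C)C)C(C)C)cc2)o1
F2 | step 7 | 4-hydroxy-6-[(E)-4-(triisopropylsilyloxy)styryl]-2H-pyran-2-one | O=c1cc(O)cc(/C=C/c2ccc(O[Si](C(C)C)(C(C)C)C(C)C)cc2)o1
F3 | step 7 | 3-{(1S,2S)-1-[3,4-bis(triisopropylsilyloxy)phenyl]-1-hydroxybut-3-en-2-yl}-4-hydroxy-6-[(E)-4-(triisopropylsilyloxy)styryl]-2H-pyran-2-one | C=C[C@H]([C@H](O)c1ccc(O[Si](C(C)C)(C(C)C)C(C)C)c(O[Si](C(C)C)(C(C)C)C(C)C)c1)c1c(O)cc(/C=C/c2ccc(O[Si](C(C)C)(C(C)C)C(C)C)cc2)oc1=O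
F4 | step 8 | (2S,3R)-3-[2-(acetoxymercurio)-1-hydroxyethyl]-2-[3,4-bis(triisopropylsilyloxy)phenyl]-6-[(E)-4-(triisopropylsilyloxy)styryl]-2,3-dihydro-4H-furo[3,2-c]pyran-4-one | CC(=O)O[Hg]CC(O)[C@H]1c2c(cc(/C=C/c3ccc(O[Si](C(C)C)(C(C)C)C(C)C)cc3)oc2=O)O[C@@H]1c1ccc(O[Si](C(C)C)(C(C)C)C(C)C)c(O[Si](C(C)C)(C(C)C)C(C)C)c1
F5 | step 8 | (2S,3R)-2-[3,4-bis(triisopropylsilyloxy)phenyl]-3-(1-hydroxyethyl)-6-[(E)-4-(triisopropylsilyloxy)styryl]-2,3-dihydro-4H-furo[3,2-c]pyran-4-one | CC(O)[C@H]1c2c(cc(/C=C/c3ccc(O[Si](C(C)C)(C(C)C)C(C)C)cc3)oc2=O)O[C@@H]1c1ccc(O[Si](C(C)C)(C(C)C)C(C)C)c(O[Si](C(C)C)(C(C)C)C(C)C)c1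
F6 | step 10 | ethyl 5-{(2S,3S)-2-[3,4-bis(triisopropylsilyloxy)phenyl]-4-oxo-6-[(E)-4-(triisopropylsilyloxy)styryl]-2,3-dihydro-4H-furo[3,2-c]pyran-3-yl}-3,5-dioxopentanoate | CCOC(=O)CC(=O)CC(=O)[C@H]1c2c(cc(/C=C/c3ccc(O[Si](C(C)C)(C(C)C)C(C)C)cc3)oc2=O)O[C@@H]1c1ccc(O[Si](C(C)C)(C(C)C)C(C)C)c(O[Si](C(C)C)(C(C)C)C(C)C)c1
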